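**Retrosynthetic overview**

1. The target comes from the 7α‑alcohol 27 by Mitsunobu inversion with acetic acid and desilylation; 27 comes from the mixed diester 24 by allylic oxidation at C7 and selective reduction of the C15 ester.
2. Diester 24 comes from the bicyclic C8 silyl enol ether 18: the C11–C16 chain is attached at C9 by Mukaiyama–Michael addition to but‑3‑en‑2‑one and Horner–Wadsworth–Emmons olefination, and C17 by methylenation of the C8 ketone.
3. Compound 18 comes from dienone 13: the C4 quaternary centre (α‑methyl, β‑CO2Me) and the 5α‑H are set by reductive methylation of a C4=C5 unsaturated ester, made from the C4 ketone through its enol triflate.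
4. Dienone 13 comes from the acyclic dienynone 12 by an enantioselective intramolecular Diels–Alder reaction that forms C6–C7 and C5–C10 and so closes rings B and A in the same step. The enabling feature: in ring B, C8 (the exocyclic‑methylene carbon, a masked ketone and hence the oxygen‑bearing carbon of a C7=C8–C9=C10 silyloxy diene) lies 1,4 to ring‑fusion carbon C5, and C5 is bonded to C4, which carries the carboxyl carbon and can serve as a ketone activating a C5≡C6 dienophile.
5. Dienynone 12 comes from hex‑5‑yn‑1‑ol by carboalumination/iodination (C20 and the E‑alkene), Stille acylation, silyl dienol ether formation and ethynyl Grignard addition to an N‑methoxy‑N‑methylamide.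

Key step: step 7

Remark (assumption on the chemistry): labdane numbering (C1–C20; C18 = 4α‑methyl, C19 = 4β‑carboxyl, C20 on C10, C17 on C8, C11–C16 chain on C9) and α/β face descriptors are used for the bicyclic compounds; the oxazaborolidine in step 7 is assumed, by analogy with its ketone‑dienophile cycloadditions, to form the quaternary carbon enantioselectively, with the face chosen by the catalyst enantiomer.

**Route**

Step 1
Reactants: 1 hex‑5‑yn‑1‑ol
Product: 3 (E)‑6‑iodo‑5‑methylhex‑5‑en‑1‑ol, via alkenylalane 2 (not isolated)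
Conditions: Me3Al, Cp2ZrCl2 (0.25 equiv), CH2Cl2, 0 °C → rt; then I2, THF, −30 → 0 °C
Reagents that add atoms: trimethylaluminium, C[Al](C)C; iodine, II
Why: Zirconium‑catalysed Negishi carboalumination adds methyl and aluminium syn across the terminal alkyne with methyl on the internal carbon, and iodinolysis proceeds with retention, so the (E)‑trisubstituted iodoalkene (future C9=C10 with C20) should form as one isomer.

Step 2
Reactants: 3 (E)‑6‑iodo‑5‑methylhex‑5‑en‑1‑ol
Product: 4 (E)‑6‑iodo‑5‑methylhex‑5‑enoic acid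
Conditions: 2,2,6,6‑tetramethylpiperidin‑1‑oxyl (cat.), PhI(OAc)2, MeCN/H2O, rt
Reagents that add atoms: water, O
Why: Nitroxyl‑catalysed oxidation in aqueous acetonitrile takes the primary alcohol through the aldehyde hydrate to the acid without touching the iodoalkene.

Step 3
Reactants: 4 (E)‑6‑iodo‑5‑methylhex‑5‑enoic acid
Product: 6 (E)‑6‑iodo‑N‑methoxy‑N,5‑dimethylhex‑5‑enamide, via acyl imidazole 5 (not isolated)
Conditions: 1,1'‑carbonyldiimidazole, CH2Cl2, rt; then MeNH(OMe)·HCl, rt
Reagents that add atoms: N,O‑dimethylhydroxylamine hydrochloride, CNOC.Cl; 1,1'‑carbonyldiimidazole, O=C(n1ccnc1)n1ccnc1 (imidazolyl group of 5 only)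
Why: Acyl imidazole formation and aminolysis give the N‑methoxy‑N‑methylamide, which later accepts exactly one equivalent of an alkynyl Grignard reagent.

Step 4
Reactants: 6 (E)‑6‑iodo‑N‑methoxy‑N,5‑dimethylhex‑5‑enamide; 7 tributyl(1‑ethoxyvinyl)stannane
Product: 9 (E)‑N‑methoxy‑N,5‑dimethyl‑7‑oxooct‑5‑enamide, via ethoxy diene 8 (not isolated)
Conditions: Pd(PPh3)4 (5 mol %), DMF, 80 °C; then 1 M HCl, THF, 0 °C → rt
Reagents that add atoms: water, O
Why: Stille coupling of the alkenyl iodide with the α‑ethoxyvinyl stannane retains the (E)‑geometry, and mild acid hydrolysis of the enol ether unmasks the methyl ketone (C7–C8).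

Step 5
Reactants: 9 (E)‑N‑methoxy‑N,5‑dimethyl‑7‑oxooct‑5‑enamide
Product: 10 (E)‑7‑[(tert‑butyldimethylsilyl)oxy]‑N‑methoxy‑N,5‑dimethylocta‑5,7‑dienamide
Conditions: TBSOTf, Et3N, CH2Cl2, −78 → 0 °C
Reagents that add atoms: tert‑butyldimethylsilyl trifluoromethanesulfonate, CC(C)(C)[Si](C)(C)OS(=O)(=O)C(F)(F)F
Why: Soft enolisation of the β,β‑disubstituted methyl enone occurs kinetically at the α'‑methyl group and should give the cross‑conjugated 2‑silyloxy diene without disturbing the (E)‑alkene.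

Step 6
Reactants: 10 (E)‑7‑[(tert‑butyldimethylsilyl)oxy]‑N‑methoxy‑N,5‑dimethylocta‑5,7‑dienamide; 11 ethynylmagnesium bromide
Product: 12 (E)‑9‑[(tert‑butyldimethylsilyl)oxy]‑7‑methyldeca‑7,9‑dien‑1‑yn‑3‑one
Conditions: THF, −78 → 0 °C; inverse quench into cold aq NaHSO4; used at once
Reagents that add atoms: none
Why: The N‑methoxy‑N‑methylamide forms a stable magnesium chelate that releases the alkynyl ketone only on quench, so over‑addition is avoided and the silyl dienol ether is untouched.

Step 7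
Reactants: 12 (E)‑9‑[(tert‑butyldimethylsilyl)oxy]‑7‑methyldeca‑7,9‑dien‑1‑yn‑3‑one
Product: 13 (4aR)‑6‑[(tert‑butyldimethylsilyl)oxy]‑4a‑methyl‑3,4,4a,7‑tetrahydronaphthalen‑1(2H)‑one (C4 ketone, C5=C6, C8=C9 silyl enol ether, 10β‑methyl)
Conditions: 1‑(2‑methylphenyl)‑3,3‑diphenyltetrahydro‑1H,3H‑pyrrolo[1,2‑c][1,3,2]oxazaborole (20 mol %, the enantiomer that gives 4aR), HNTf2 (18 mol %), CH2Cl2, −78 → −40 °C; Et3N quench
Reagents that add atoms: none
Why: Coordination of the boron of the N‑protonated oxazaborolidine to the C4 carbonyl lowers the LUMO of the ynone, and an asynchronous normal‑demand [4+2] cycloaddition follows in which the nucleophilic terminus C7 of the 2‑silyloxy diene bonds to the β‑carbon C6 slightly ahead of C10 to C5. The closest known reaction types are the oxazaborolidinium‑catalysed enantioselective Diels–Alder reactions of acetylenic ketones and of 2‑silyloxy dienes, and the catalysed intramolecular Diels–Alder reaction of tethered trienes. Ring B is closed as the new six‑membered cyclohexa‑1,4‑diene of the cycloaddition itself, and ring A is closed at the same time through the C1–C2–C3–C4 tether in the fused mode, both new bonds lying in six‑membered rings. C10 is the only stereocentre created, because the alkyne leaves C5 trigonal; its configuration is set by the catalyst, which shields one face of the bound ynone, while the short tether allows only one folding and the (E)‑C9=C10 geometry from step 1 places the tether outside and the methyl inside the diene. The step needs enantiofacial selectivity and the C6–C7/C5–C10 pairing: the pairing is enforced by the tether and is also the electronically matched orientation, the quaternary C10 prevents aromatisation of the product, and the low temperature should keep the uncatalysed background reaction slow.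

Step 8
Reactants: 13 (4aR)‑6‑[(tert‑butyldimethylsilyl)oxy]‑4a‑methyl‑3,4,4a,7‑tetrahydronaphthalen‑1(2H)‑one
Product: 15 (4aR)‑6‑[(tert‑butyldimethylsilyl)oxy]‑4a‑methyl‑2,3,4,4a,7,8‑hexahydronaphthalen‑1‑yl trifluoromethanesulfonate, via lithium enolate 14 (not isolated)
Conditions: LiBH(s‑Bu)3, THF, −78 °C; then PhNTf2, −78 → 0 °C
Reagents that add atoms: N‑phenylbis(trifluoromethanesulfonimide), O=S(=O)(N(c1ccccc1)S(=O)(=O)C(F)(F)F)C(F)(F)F; lithium tri‑sec‑butylborohydride, [Li+].CCC(C)[BH-](C(C)CC)C(C)CC (lithium counter‑ion of 14 only)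
Why: Conjugate reduction of the s‑cis enone by the bulky borohydride gives the C4–C5 enolate regiospecifically, and O‑sulfonylation traps it as the tetrasubstituted enol triflate.

Step 9
Reactants: 15 the enol triflate
Product: 16 methyl (4aR)‑6‑[(tert‑butyldimethylsilyl)oxy]‑4a‑methyl‑2,3,4,4a,7,8‑hexahydronaphthalene‑1‑carboxylate
Conditions: Pd(OAc)2 (5 mol %), 1,1'‑bis(diphenylphosphino)ferrocene (10 mol %), CO (1 atm), MeOH, Et3N (excess), DMF, 60 °C
Reagents that add atoms: carbon monoxide, [C-]#[O+]; methanol, CO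
Why: Palladium‑catalysed methoxycarbonylation of the enol triflate installs C19 as the C4=C5 conjugated methyl ester.

Step 10
Reactants: 16 the unsaturated ester
Product: 18 methyl (1S,4aS,8aR)‑6‑[(tert‑butyldimethylsilyl)oxy]‑1,4a‑dimethyl‑1,2,3,4,4a,7,8,8a‑octahydronaphthalene‑1‑carboxylate (4α‑methyl, 4β‑CO2Me, 5α‑H, 10β‑methyl), via lithium ester enolate 17 (not isolated)
Conditions: Li, NH3 (l), THF, t‑BuOH (1 equiv), −78 °C; isoprene; then MeI, −78 → −33 °C
Reagents that add atoms: iodomethane, CI; lithium, [Li] (counter‑ion of 17 only)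
Why: Birch‑type reductive alkylation: C5 of the reduced unsaturated ester is protonated axially from the α face to give the trans ring fusion, as in dissolving‑metal reductions of 19‑methyl‑4‑en‑3‑ones, and the ester enolate is then methylated from the α face, anti to the axial C10 methyl, so that CO2Me ends axial (β).

Step 11
Reactants: 18 the bicyclic silyl enol ether; 19 but‑3‑en‑2‑one
Product: 20 methyl 8,13‑dioxo‑14,15,17‑trinor‑9βH‑labdan‑19‑oate (3‑oxobutyl chain on C9, α)
Conditions: TiCl4, CH2Cl2, −78 °C; aq K2CO3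
Reagents that add atoms: none
Why: Mukaiyama–Michael addition of the regiodefined silyl enol ether places the chain on C9 only; attack anti to the C10 methyl is expected to give the 9α epimer, which is corrected in step 12.

Step 12
Reactants: 20 the diketone; 21 triethyl phosphonoacetate
Product: 23 15‑ethyl 19‑methyl 8‑oxo‑17‑norlabd‑13E‑ene‑15,19‑dioate, via 9‑epimeric keto enoate 22 (not isolated)
Conditions: NaH, THF, 0 °C → rt; then NaOEt (cat.), EtOH, rt
Reagents that add atoms: none
Why: Horner–Wadsworth–Emmons olefination should occur at the unhindered methyl ketone (the C8 carbonyl is flanked by a tertiary carbon next to quaternary C10) and favour the (E)‑enoate, any minor (Z)‑isomer being removed by chromatography; ethoxide then equilibrates C9 through the C8 enolate to the equatorial 9β side chain.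

Step 13
Reactants: 23 the keto enoate
Product: 24 15‑ethyl 19‑methyl labda‑8(17),13E‑diene‑15,19‑dioate
Conditions: Zn, CH2Br2, TiCl4, THF/CH2Cl2, 0 °C → rt
Reagents that add atoms: dibromomethane, BrCBr
Why: Takai–Lombardo methylenation is non‑basic and should convert the hindered, epimerisable C8 ketone into the exocyclic methylene without touching the esters or C9.

Step 14
Reactants: 24 the diene diester
Product: 25 15‑ethyl 19‑methyl 7α‑hydroxylabda‑8(17),13E‑diene‑15,19‑dioate
Conditions: SeO2 (0.5 equiv), t‑BuOOH, CH2Cl2, 0 °C → rt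
Reagents that add atoms: tert‑butyl hydroperoxide, CC(C)(C)OO
Why: Riley allylic oxidation (ene reaction, then [2,3]‑shift) of the 1,1‑disubstituted alkene hydroxylates the allylic methylene C7 with the exocyclic double bond restored and the oxygen delivered axially (7α); the electron‑poor enoate alkene and the hindered C9–H should not react.

Step 15
Reactants: 25 the 7α‑hydroxy diester
Product: 26 methyl 7α,15‑dihydroxylabda‑8(17),13E‑dien‑19‑oate
Conditions: i‑Bu2AlH, CH2Cl2, −78 °C; aq sodium potassium tartrate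
Reagents that add atoms: none
Why: The unhindered conjugated ethyl ester is reduced to the allylic alcohol, while the axial, neopentyl C19 methyl ester, shielded by the 1,3‑diaxial C10 methyl, should survive.

Step 16
Reactants: 26 the diol
Product: 27 methyl 15‑[(tert‑butyldimethylsilyl)oxy]‑7α‑hydroxylabda‑8(17),13E‑dien‑19‑oate
Conditions: TBSCl (1.05 equiv), imidazole, CH2Cl2, 0 °C
Reagents that add atoms: tert‑butyl(chloro)dimethylsilane, CC(C)(C)[Si](C)(C)Cl
Why: The primary allylic hydroxyl is silylated much faster than the axial secondary one.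

Step 17
Reactants: 27 the 7α‑alcohol
Product: 28 methyl 7β‑acetoxy‑15‑[(tert‑butyldimethylsilyl)oxy]labda‑8(17),13E‑dien‑19‑oate
Conditions: AcOH, PPh3, diisopropyl azodicarboxylate, toluene, 0 °C → rt
Reagents that add atoms: acetic acid, CC(=O)O
Why: In the Mitsunobu reaction acetate displaces the activated axial 7α‑oxyphosphonium group from the open equatorial direction (SN2), giving the equatorial 7β‑acetate with inversion.

Step 18
Reactants: 28 the silyl ether acetate
Product: 29 methyl (4S,5R,7S,9R,10R)‑7‑acetoxy‑15‑hydroxylabda‑8(17),13E‑dien‑19‑oate (target)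
Conditions: HF·pyridine, pyridine, THF, 0 °C → rt
Reagents that add atoms: none
Why: Buffered fluoride cleaves the primary silyl ether and leaves both esters, including the allylic acetate, intact.

**Compound list**

1 | hex‑5‑yn‑1‑ol | C#CCCCCO | starting material
2 | dimethyl[(1E)‑6‑(dimethylalumanyloxy)‑2‑methylhex‑1‑en‑1‑yl]alumane | C[Al](C)OCCCC/C(C)=C/[Al](C)C | intermediate (not isolated)
3 | (E)‑6‑iodo‑5‑methylhex‑5‑en‑1‑ol | OCCCC/C(C)=C/I | intermediate
4 | (E)‑6‑iodo‑5‑methylhex‑5‑enoic acid | OC(=O)CCC/C(C)=C/I | intermediate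
5 | (E)‑1‑(1H‑imidazol‑1‑yl)‑6‑iodo‑5‑methylhex‑5‑en‑1‑one | O=C(CCC/C(C)=C/I)n1ccnc1 | intermediate (not isolated)
6 | (E)‑6‑iodo‑N‑methoxy‑N,5‑dimethylhex‑5‑enamide | CON(C)C(=O)CCC/C(C)=C/I | intermediate
7 | tributyl(1‑ethoxyvinyl)stannane | CCCC[Sn](CCCC)(CCCC)C(=C)OCC | starting material
8 | (E)‑7‑ethoxy‑N‑methoxy‑N,5‑dimethylocta‑5,7‑dienamide | C=C(OCC)/C=C(\C)CCCC(=O)N(C)OC | intermediate (not isolated)
9 | (E)‑N‑methoxy‑N,5‑dimethyl‑7‑oxooct‑5‑enamide | CC(=O)/C=C(\C)CCCC(=O)N(C)OC | intermediate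
10 | (E)‑7‑[(tert‑butyldimethylsilyl)oxy]‑N‑methoxy‑N,5‑dimethylocta‑5,7‑dienamide | C=C(O[Si](C)(C)C(C)(C)C)/C=C(\C)CCCC(=O)N(C)OC | intermediate
11 | ethynylmagnesium bromide | C#C[Mg]Br | starting material
12 | (E)‑9‑[(tert‑butyldimethylsilyl)oxy]‑7‑methyldeca‑7,9‑dien‑1‑yn‑3‑one | C#CC(=O)CCC/C(C)=C/C(=C)O[Si](C)(C)C(C)(C)C | intermediate
13 | (4aR)‑6‑[(tert‑butyldimethylsilyl)oxy]‑4a‑methyl‑3,4,4a,7‑tetrahydronaphthalen‑1(2H)‑one | CC(C)(C)[Si](C)(C)OC=1CC=C2[C@](C)(CCCC2=O)C=1 | intermediate
14 | lithium (4aR)‑6‑[(tert‑butyldimethylsilyl)oxy]‑4a‑methyl‑2,3,4,4a,7,8‑hexahydronaphthalen‑1‑olate | [Li+].CC(C)(C)[Si](C)(C)OC=1CCC2=C([O-])CCC[C@]2(C)C=1 | intermediate (not isolated)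
15 | (4aR)‑6‑[(tert‑butyldimethylsilyl)oxy]‑4a‑methyl‑2,3,4,4a,7,8‑hexahydronaphthalen‑1‑yl trifluoromethanesulfonate | CC(C)(C)[Si](C)(C)OC=1CCC2=C(OS(=O)(=O)C(F)(F)F)CCC[C@]2(C)C=1 | intermediate
16 | methyl (4aR)‑6‑[(tert‑butyldimethylsilyl)oxy]‑4a‑methyl‑2,3,4,4a,7,8‑hexahydronaphthalene‑1‑carboxylate | CC(C)(C)[Si](C)(C)OC=1CCC2=C(C(=O)OC)CCC[C@]2(C)C=1 | intermediate
17 | lithium ester enolate of the 5α‑H reduced ester (C4=C19 enolate) | [Li+].CC(C)(C)[Si](C)(C)OC=1CC[C@@H]2[C@](C)(CCCC2=C([O-])OC)C=1 | intermediate (not isolated)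
18 | methyl (1S,4aS,8aR)‑6‑[(tert‑butyldimethylsilyl)oxy]‑1,4a‑dimethyl‑1,2,3,4,4a,7,8,8a‑octahydronaphthalene‑1‑carboxylate | CC(C)(C)[Si](C)(C)OC=1CC[C@@H]2[C@](C)(CCC[C@]2(C)C(=O)OC)C=1 | intermediate
19 | but‑3‑en‑2‑one | C=CC(C)=O | starting material
20 | methyl 8,13‑dioxo‑14,15,17‑trinor‑9βH‑labdan‑19‑oate (9α side chain) | O=C1CC[C@@H]2[C@](C)(CCC[C@]2(C)C(=O)OC)[C@@H]1CCC(C)=O | intermediate
21 | triethyl phosphonoacetate | CCOC(=O)CP(=O)(OCC)OCC | starting material
22 | 15‑ethyl 19‑methyl 8‑oxo‑17‑nor‑9βH‑labd‑13E‑ene‑15,19‑dioate (9α side chain) | O=C1CC[C@@H]2[C@](C)(CCC[C@]2(C)C(=O)OC)[C@@H]1CC/C(C)=C/C(=O)OCC | intermediate (not isolated)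
23 | 15‑ethyl 19‑methyl 8‑oxo‑17‑norlabd‑13E‑ene‑15,19‑dioate | O=C1CC[C@@H]2[C@](C)(CCC[C@]2(C)C(=O)OC)[C@H]1CC/C(C)=C/C(=O)OCC | intermediate
24 | 15‑ethyl 19‑methyl labda‑8(17),13E‑diene‑15,19‑dioate | C=C1CC[C@@H]2[C@](C)(CCC[C@]2(C)C(=O)OC)[C@H]1CC/C(C)=C/C(=O)OCC | intermediate
25 | 15‑ethyl 19‑methyl 7α‑hydroxylabda‑8(17),13E‑diene‑15,19‑dioate | C=C1[C@H](O)C[C@@H]2[C@](C)(CCC[C@]2(C)C(=O)OC)[C@H]1CC/C(C)=C/C(=O)OCC | intermediate
26 | methyl 7α,15‑dihydroxylabda‑8(17),13E‑dien‑19‑oate | C=C1[C@H](O)C[C@@H]2[C@](C)(CCC[C@]2(C)C(=O)OC)[C@H]1CC/C(C)=C/CO | intermediate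
27 | methyl 15‑[(tert‑butyldimethylsilyl)oxy]‑7α‑hydroxylabda‑8(17),13E‑dien‑19‑oate | C=C1[C@H](O)C[C@@H]2[C@](C)(CCC[C@]2(C)C(=O)OC)[C@H]1CC/C(C)=C/CO[Si](C)(C)C(C)(C)C | intermediate
28 | methyl 7β‑acetoxy‑15‑[(tert‑butyldimethylsilyl)oxy]labda‑8(17),13E‑dien‑19‑oate | C=C1[C@@H](OC(C)=O)C[C@@H]2[C@](C)(CCC[C@]2(C)C(=O)OC)[C@H]1CC/C(C)=C/CO[Si](C)(C)C(C)(C)C | intermediate
29 | methyl (4S,5R,7S,9R,10R)‑7‑acetoxy‑15‑hydroxylabda‑8(17),13E‑dien‑19‑oate | C=C1[C@@H](OC(C)=O)C[C@@H]2[C@](C)(CCC[C@]2(C)C(=O)OC)[C@H]1CC/C(C)=C/CO | target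

**Step count and risks**

Total step count: 18. Longest linear sequence: 18 steps (from 1).

Steps most likely to fail:

Step 7. The risk is weak enantiofacial discrimination, because the only stereocentre formed (C10) lies at the diene terminus remote from the catalyst‑bound C4 carbonyl, together with a racemic uncatalysed cyclisation of the reactive ynone. The fallback sets out from amide 10. Vinylmagnesium bromide would give the vinyl ketone (E)‑9‑[(tert‑butyldimethylsilyl)oxy]‑7‑methyldeca‑1,7,9‑trien‑3‑one F1. Its cyclisation under the same protonated oxazaborolidine, used as whichever enantiomer delivers the (4aR,8aS)‑adduct, or under a chiral N‑triflyl phosphoramide Brønsted acid, is an enone/silyloxy‑diene Diels–Alder reaction in which the catalyst differentiates the faces of the prochiral dienophile carbon C5 next to the carbonyl and the endo rule relays this to C10, giving the cis‑fused ketone (4aR,8aS)‑6‑[(tert‑butyldimethylsilyl)oxy]‑4a‑methyl‑3,4,4a,7,8,8a‑hexahydronaphthalen‑1(2H)‑one F2. Thermodynamic enol triflate formation towards the ring‑fusion carbon (Tf2O, 2,6‑di‑tert‑butyl‑4‑methylpyridine, CH2Cl2) erases C5 and returns to the route at triflate 15.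

Step 11. The risk is that no C–C bond forms at the neopentyl‑like C9 next to quaternary C10, with protodesilylation of the enol ether or polymerisation of the enone taking over. The fallback sets out from 18. The small, highly electrophilic N,N‑dimethylmethyleneiminium iodide (CH2Cl2, rt) would give the Mannich base methyl 9α‑[(dimethylamino)methyl]‑8‑oxo‑11,12,13,14,15,16,17‑heptanor‑9βH‑labdan‑19‑oate F3. Quaternisation with MeI and elimination with NaHCO3 would give the α‑methylene ketone methyl 8‑oxo‑12,13,14,15,16,17‑hexanorlabd‑9(11)‑en‑19‑oate F4. Mukaiyama–Michael addition of 2‑(trimethylsilyloxy)propene (TiCl4, CH2Cl2, −78 °C) to its unhindered exocyclic CH2 terminus, followed by protonation of the C8 enolate from the α face, would give the 9β‑diketone methyl 8,13‑dioxo‑14,15,17‑trinorlabdan‑19‑oate F5. Under the olefination conditions of step 12 (no epimerisation then needed) F5 returns to the route at 23.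

Step 17. The risk is allylic transposition by attack of acetate at the exocyclic methylene carbon (SN2′), or elimination to a diene, instead of direct inversion. The fallback sets out from 27. Oxidation with MnO2 (CH2Cl2) would give the α‑methylene ketone methyl 15‑[(tert‑butyldimethylsilyl)oxy]‑7‑oxolabda‑8(17),13E‑dien‑19‑oate F6. Luche reduction (NaBH4, CeCl3·7H2O, MeOH, −78 °C; axial hydride delivery) would give the equatorial alcohol methyl 15‑[(tert‑butyldimethylsilyl)oxy]‑7β‑hydroxylabda‑8(17),13E‑dien‑19‑oate F7. Acetylation (Ac2O, 4‑(dimethylamino)pyridine, pyridine) returns to the route at 28.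

Further compounds
F1 | step 7 | (E)‑9‑[(tert‑butyldimethylsilyl)oxy]‑7‑methyldeca‑1,7,9‑trien‑3‑one | C=CC(=O)CCC/C(C)=C/C(=C)O[Si](C)(C)C(C)(C)C
F2 | step 7 | (4aR,8aS)‑6‑[(tert‑butyldimethylsilyl)oxy]‑4a‑methyl‑3,4,4a,7,8,8a‑hexahydronaphthalen‑1(2H)‑one | CC(C)(C)[Si](C)(C)OC=1CC[C@H]2[C@](C)(CCCC2=O)C=1
F3 | step 11 | methyl 9α‑[(dimethylamino)methyl]‑8‑oxo‑11,12,13,14,15,16,17‑heptanor‑9βH‑labdan‑19‑oate | O=C1CC[C@@H]2[C@](C)(CCC[C@]2(C)C(=O)OC)[C@@H]1CN(C)C
F4 | step 11 | methyl 8‑oxo‑12,13,14,15,16,17‑hexanorlabd‑9(11)‑en‑19‑oate | O=C1CC[C@@H]2[C@](C)(CCC[C@]2(C)C(=O)OC)C1=C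
F5 | step 11 | methyl 8,13‑dioxo‑14,15,17‑trinorlabdan‑19‑oate | O=C1CC[C@@H]2[C@](C)(CCC[C@]2(C)C(=O)OC)[C@H]1CCC(C)=O
F6 | step 17 | methyl 15‑[(tert‑butyldimethylsilyl)oxy]‑7‑oxolabda‑8(17),13E‑dien‑19‑oate | C=C1C(=O)C[C@@H]2[C@](C)(CCC[C@]2(C)C(=O)OC)[C@H]1CC/C(C)=C/CO[Si](C)(C)C(C)(C)C
F7 | step 17 | methyl 15‑[(tert‑butyldimethylsilyl)oxy]‑7β‑hydroxylabda‑8(17),13E‑dien‑19‑oate | C=C1[C@@H](O)C[C@@H]2[C@](C)(CCC[C@]2(C)C(=O)OC)[C@H]1CC/C(C)=C/CO[Si](C)(C)C(C)(C)C
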